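The cyclohexenone is closed by joining the ring carbonyl carbon C1 to the quaternary carbon C6. The route exploits the cis-1,3 relation on this ring between the C4 oxygen and the C6 branch, whose aroyl carbon can sit at the carboxyl level: tied to the C4 oxygen as an unsaturated δ-lactone, it makes C6 the β-carbon of an acceptor that an aldehyde chain on C4 can reach from one face only. A SmI2 ketyl–olefin cyclization (6-exo-trig) of this aldehyde lactone gives a 2-oxabicyclo[3.3.1]nonane in which C4 sets C6; the temporary lactone then steers exo methylation of the branch and is opened by an aryllithium to the aryl ketone.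

Key step: step 7

Remark: atom labels follow the target ring, C1 (C=O), C2=C3, C4 (OMe), C5 (CH2), C6 (quaternary); the branch is Cα (CHMe) plus the aroyl carbon. The hydroxyl configuration drawn for the products of step 7 is the expected one and is erased in step 8.

Step 1
Reactants: 1 (R)-1,2-epoxy-5-hexene; 2 ethyl propiolate
Product: 4 ethyl (5R)-5-hydroxynon-8-en-2-ynoate, via ethyl 3-lithiopropiolate 3 (not isolated)
Conditions: 2, n-BuLi, THF, −78 °C; BF3·OEt2; then 1, −78 °C
Reagents that add atoms: none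
Why: Alkynylborane opening of the terminal epoxide at its CH2 (Yamaguchi–Hirao alkynylation) leaves the carbinol stereocentre, the later C4, untouched.

Step 2
Reactants: 4 ethyl (5R)-5-hydroxynon-8-en-2-ynoate
Product: 6 (6R)-6-(but-3-en-1-yl)-4-methoxy-5,6-dihydro-2H-pyran-2-one, via E-methoxyenoate 5 (not isolated)
Conditions: NaOMe (0.3 equiv), MeOH, 0 °C to rt
Reagents that add atoms: methanol, CO
Why: Oxa-Michael addition of methoxide to the ynoate should give the E-β-methoxy enoate, whose ester is cis to the hydroxyalkyl chain and lactonizes at once.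

Step 3
Reactants: 6 (6R)-6-(but-3-en-1-yl)-4-methoxy-5,6-dihydro-2H-pyran-2-one
Product: 7 (6R)-6-(but-3-en-1-yl)oxane-2,4-dione
Conditions: 2 M HCl, THF, 40 °C
Reagents that add atoms: water, O
Why: Acid hydrolysis of the vinylogous methyl carbonate (enol ether hydrolysis) should free the β-keto lactone without touching the remote stereocentre.

Step 4
Reactants: 7 (6R)-6-(but-3-en-1-yl)oxane-2,4-dione
Product: 8 (2R)-2-(but-3-en-1-yl)-6-oxo-3,6-dihydro-2H-pyran-4-yl trifluoromethanesulfonate
Conditions: Tf2O, Et3N, CH2Cl2, −78 °C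
Reagents that add atoms: triflic anhydride, O=S(=O)(OS(=O)(=O)C(F)(F)F)C(F)(F)F
Why: O-Sulfonylation of the enol form of the β-keto lactone gives the vinyl triflate at the future C6.

Step 5
Reactants: 8 (2R)-2-(but-3-en-1-yl)-6-oxo-3,6-dihydro-2H-pyran-4-yl trifluoromethanesulfonate
Product: 10 (2R)-6-oxo-2-(3-oxopropyl)-3,6-dihydro-2H-pyran-4-yl trifluoromethanesulfonate, via ozonide 9 (not isolated)
Conditions: O3, CH2Cl2, −78 °C; then PPh3, −78 °C to rt
Reagents that add atoms: ozone, [O-][O+]=O
Why: Ozonolysis with reductive work-up should cleave only the terminal alkene, since the triflyloxy enoate alkene is strongly electron-poor, and gives the aldehyde that becomes C1.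

Step 6
Reactants: 10 (2R)-6-oxo-2-(3-oxopropyl)-3,6-dihydro-2H-pyran-4-yl trifluoromethanesulfonate
Product: 11 3-[(2R)-4-allyl-6-oxo-3,6-dihydro-2H-pyran-2-yl]propanal
Conditions: allylSnBu3, Pd(PPh3)4 (5 mol%), LiCl, THF, 60 °C
Reagents that add atoms: allyltributylstannane, C=CC[Sn](CCCC)(CCCC)CCCC
Why: Stille coupling of the vinyl triflate installs the allyl group on the future C6 under neutral conditions that an aldehyde tolerates.

Step 7
Reactants: 11 3-[(2R)-4-allyl-6-oxo-3,6-dihydro-2H-pyran-2-yl]propanal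
Product: 14 (1R,5S,6R)-5-allyl-6-hydroxy-2-oxabicyclo[3.3.1]nonan-3-one, via samarium ketyl 12 (not isolated), via samarium enolate 13 (not isolated)
Conditions: SmI2 (2.5 equiv), HMPA, t-BuOH (2 equiv), THF, −78 to 0 °C, 0.01 M, slow addition of 11
Reagents that add atoms: none
Why: SmI2 reduces the aldehyde to the samarium ketyl 12, which adds to C6, the β-carbon of the unsaturated lactone, and a second electron transfer gives the samarium enolate 13 that tert-butanol protonates at Cα. The closest known reaction type is the SmI2–HMPA ketyl–olefin (aldehyde–enoate) reductive cyclization, which is established for bridged rings with quaternary carbons. The carbocycle closes 6-exo-trig across the 2- and 4-positions of the dihydropyranone and gives the 2-oxabicyclo[3.3.1]nonane, the lactone ring being already present. C6 is controlled by C4, because the three-atom tether on C4 can bond to C6 only on its own face, which places the lactone oxygen and the Cα branch cis as the target requires; the carbinol centre (hydroxyl expected anti to the lactone CH2, away from the developing enolate) is removed in step 8. The step needs cyclization to outrun pinacol coupling and simple reduction and needs attack at C6 and not at Cα or the allyl group, which high dilution, HMPA, the polarized and only trisubstituted acceptor and the unactivated allyl alkene should secure.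

Step 8
Reactants: 14 (1R,5S,6R)-5-allyl-6-hydroxy-2-oxabicyclo[3.3.1]nonan-3-one
Product: 15 (1R,5S)-5-allyl-2-oxabicyclo[3.3.1]nonane-3,6-dione
Conditions: Dess–Martin periodinane, CH2Cl2, rt
Reagents that add atoms: none
Why: Dess–Martin oxidation of the hindered secondary alcohol brings C1 to the ketone level under neutral conditions.

Step 9
Reactants: 15 (1R,5S)-5-allyl-2-oxabicyclo[3.3.1]nonane-3,6-dione
Product: 16 (1R,5S)-5-allyl-6-[(tert-butyldimethylsilyl)oxy]-2-oxabicyclo[3.3.1]non-6-en-3-one
Conditions: TBSOTf (1.1 equiv), Et3N, CH2Cl2, −78 to 0 °C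
Reagents that add atoms: tert-butyldimethylsilyl triflate, CC(C)(C)[Si](C)(C)OS(=O)(=O)C(F)(F)F
Why: Soft enolization silylates the ketone much faster than the lactone and only towards C2, since C6 is quaternary; the silyl enol ether masks C1 and is the later handle for desaturation.

Step 10
Reactants: 16 (1R,5S)-5-allyl-6-[(tert-butyldimethylsilyl)oxy]-2-oxabicyclo[3.3.1]non-6-en-3-one
Product: 18 (1R,4R,5S)-5-allyl-6-[(tert-butyldimethylsilyl)oxy]-4-methyl-2-oxabicyclo[3.3.1]non-6-en-3-one, via lithium enolate 17 (not isolated)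
Conditions: lithium diisopropylamide (1.05 equiv), THF, −78 °C; MeI, −78 to −40 °C
Reagents that add atoms: iodomethane, CI
Why: Enolate alkylation of the bridged δ-lactone should occur on the exo face (axial attack, anti to the carbocyclic bridge that covers the endo face and to the C6–C1 bond), which sets Cα as R.

Step 11
Reactants: 18 (1R,4R,5S)-5-allyl-6-[(tert-butyldimethylsilyl)oxy]-4-methyl-2-oxabicyclo[3.3.1]non-6-en-3-one; 19 4-bromo-1,2-dimethoxybenzene
Product: 22 (2R)-2-[(1S,5R)-1-allyl-2-[(tert-butyldimethylsilyl)oxy]-5-hydroxycyclohex-2-en-1-yl]-1-(3,4-dimethoxyphenyl)propan-1-one, via 3,4-dimethoxyphenyllithium 20 (not isolated), via lithium lactolate 21 (not isolated)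
Conditions: 19, n-BuLi, THF, −78 °C; then 18, −78 °C; AcOH, −78 °C
Reagents that add atoms: none
Why: The aryllithium should add once to the lactone because the tetrahedral lithium lactolate persists at −78 °C, and protonation releases the δ-hydroxy aryl ketone, cleaving the temporary C4–O–acyl bond without touching a stereocentre.

Step 12
Reactants: 22 (2R)-2-[(1S,5R)-1-allyl-2-[(tert-butyldimethylsilyl)oxy]-5-hydroxycyclohex-2-en-1-yl]-1-(3,4-dimethoxyphenyl)propan-1-one
Product: 23 (4S,6S)-6-allyl-6-[(2R)-1-(3,4-dimethoxyphenyl)-1-oxopropan-2-yl]-4-hydroxycyclohex-2-en-1-one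
Conditions: Pd(OAc)2 (1.1 equiv), MeCN, rt
Reagents that add atoms: none
Why: Saegusa–Ito oxidation of the silyl enol ether can eliminate only towards C3 and so gives the C2=C3 enone.

Step 13
Reactants: 23 (4S,6S)-6-allyl-6-[(2R)-1-(3,4-dimethoxyphenyl)-1-oxopropan-2-yl]-4-hydroxycyclohex-2-en-1-one
Product: 24 (4S,6S)-6-allyl-6-[(2R)-1-(3,4-dimethoxyphenyl)-1-oxopropan-2-yl]-4-methoxycyclohex-2-en-1-one
Conditions: Me3OBF4, 1,8-bis(dimethylamino)naphthalene, CH2Cl2, 0 °C to rt
Reagents that add atoms: trimethyloxonium tetrafluoroborate, C[O+](C)C.F[B-](F)(F)F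
Why: O-Methylation with the oxonium salt buffered by a non-nucleophilic base forms no enolate, so the Cα centre next to the aryl ketone and the γ-oxygenated enone should survive.

Compound list
1 | (R)-1,2-epoxy-5-hexene, (2R)-2-(but-3-en-1-yl)oxirane | C=CCC[C@@H]1CO1 | starting material
2 | ethyl propiolate | C#CC(=O)OCC | starting material
3 | ethyl 3-lithiopropiolate | [Li]C#CC(=O)OCC | intermediate
4 | ethyl (5R)-5-hydroxynon-8-en-2-ynoate | CCOC(=O)C#CC[C@H](O)CCC=C | intermediate
5 | E-methoxyenoate, ethyl (2E,5R)-5-hydroxy-3-methoxynona-2,8-dienoate | CCOC(=O)/C=C(/OC)C[C@H](O)CCC=C | intermediate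
6 | (6R)-6-(but-3-en-1-yl)-4-methoxy-5,6-dihydro-2H-pyran-2-one | COC1=CC(=O)O[C@H](CCC=C)C1 | intermediate
7 | (6R)-6-(but-3-en-1-yl)oxane-2,4-dione | O=C1CC(=O)O[C@H](CCC=C)C1 | intermediate
8 | (2R)-2-(but-3-en-1-yl)-6-oxo-3,6-dihydro-2H-pyran-4-yl trifluoromethanesulfonate | FC(F)(F)S(=O)(=O)OC1=CC(=O)O[C@H](CCC=C)C1 | intermediate
9 | ozonide, the 1,2,4-trioxolan-3-yl derivative of 8 (mixture at the trioxolane carbon) | FC(F)(F)S(=O)(=O)OC1=CC(=O)O[C@H](CCC2OCOO2)C1 | intermediate
10 | (2R)-6-oxo-2-(3-oxopropyl)-3,6-dihydro-2H-pyran-4-yl trifluoromethanesulfonate | FC(F)(F)S(=O)(=O)OC1=CC(=O)O[C@H](CCC=O)C1 | intermediate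
11 | 3-[(2R)-4-allyl-6-oxo-3,6-dihydro-2H-pyran-2-yl]propanal | C=CCC1=CC(=O)O[C@H](CCC=O)C1 | intermediate
12 | samarium ketyl of 11 (O-bound trivalent samarium, radical at C1) | C=CCC1=CC(=O)O[C@H](CC[CH]O[Sm](I)I)C1 | intermediate
13 | samarium enolate, cyclized bis-samarium alkoxide and lactone enolate | C=CC[C@@]12C=C(O[Sm](I)I)O[C@@H](C1)CC[C@H]2O[Sm](I)I | intermediate
14 | (1R,5S,6R)-5-allyl-6-hydroxy-2-oxabicyclo[3.3.1]nonan-3-one | C=CC[C@@]12CC(=O)O[C@@H](C1)CC[C@H]2O | intermediate
15 | (1R,5S)-5-allyl-2-oxabicyclo[3.3.1]nonane-3,6-dione | C=CC[C@@]12CC(=O)O[C@@H](C1)CCC2=O | intermediate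
16 | (1R,5S)-5-allyl-6-[(tert-butyldimethylsilyl)oxy]-2-oxabicyclo[3.3.1]non-6-en-3-one | C=CC[C@@]12CC(=O)O[C@@H](C1)CC=C2O[Si](C)(C)C(C)(C)C | intermediate
17 | lithium enolate of lactone 16 | C=CC[C@@]12C=C(O[Li])O[C@@H](C1)CC=C2O[Si](C)(C)C(C)(C)C | intermediate
18 | (1R,4R,5S)-5-allyl-6-[(tert-butyldimethylsilyl)oxy]-4-methyl-2-oxabicyclo[3.3.1]non-6-en-3-one | C=CC[C@@]12[C@@H](C)C(=O)O[C@@H](C1)CC=C2O[Si](C)(C)C(C)(C)C | intermediate
19 | 4-bromo-1,2-dimethoxybenzene | COc1ccc(Br)cc1OC | starting material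
20 | 3,4-dimethoxyphenyllithium | COc1ccc([Li])cc1OC | intermediate
21 | lithium lactolate, tetrahedral adduct of 20 to 18 (hemiketal carbon undefined) | C=CC[C@@]12[C@@H](C)C(O[Li])(c3ccc(OC)c(OC)c3)O[C@@H](C1)CC=C2O[Si](C)(C)C(C)(C)C | intermediate
22 | (2R)-2-[(1S,5R)-1-allyl-2-[(tert-butyldimethylsilyl)oxy]-5-hydroxycyclohex-2-en-1-yl]-1-(3,4-dimethoxyphenyl)propan-1-one | C=CC[C@@]1([C@@H](C)C(=O)c2ccc(OC)c(OC)c2)C[C@H](O)CC=C1O[Si](C)(C)C(C)(C)C | intermediate
23 | (4S,6S)-6-allyl-6-[(2R)-1-(3,4-dimethoxyphenyl)-1-oxopropan-2-yl]-4-hydroxycyclohex-2-en-1-one | C=CC[C@@]1([C@@H](C)C(=O)c2ccc(OC)c(OC)c2)C[C@H](O)C=CC1=O | intermediate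
24 | (4S,6S)-6-allyl-6-[(2R)-1-(3,4-dimethoxyphenyl)-1-oxopropan-2-yl]-4-methoxycyclohex-2-en-1-one | C=CC[C@@]1([C@@H](C)C(=O)c2ccc(OC)c(OC)c2)C[C@H](OC)C=CC1=O | target

Total step count: 13. Longest linear sequence: 13 steps, from epoxide 1 to target 24; the aryllithium is made in the flask within step 11.

Steps most likely to fail

Step 7, the key step. The ketyl may be reduced on to the alcohol or dimerize (pinacol coupling) before it reaches the fully substituted β-carbon, or electron transfer to the unsaturated lactone may simply saturate it. The fallback is a tin hydride acyl radical cyclization, which also delivers the ketone level directly. Aldehyde 11 would be oxidized (NaClO2, NaH2PO4, 2-methyl-2-butene, t-BuOH/H2O) to the carboxylic acid F1 and converted (PhSeSePh, PBu3, CH2Cl2) into the Se-phenyl selenoester F2. Slow addition of Bu3SnH with AIBN in benzene at 80 °C should generate the acyl radical, which adds 6-exo-trig to C6 under the same tether control; hydrogen transfer to Cα then gives keto lactone 15. The route is rejoined at 15 and step 8 is not needed.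

Step 11. The aryllithium may act as a base at the hindered lactone (enolization, with loss of the Cα configuration on quench) or add a second time if the lactolate collapses early. The fallback goes through the aldehyde oxidation level. Lactone 18 would be reduced with iBu2AlH at −78 °C to the lactol F3, whose open hydroxy aldehyde form should take up 20 (2.5 equiv) to give the diol F4. MnO2 in CH2Cl2 should then oxidize only the electron-rich benzylic alcohol and return hydroxy ketone 22.

Step 13. Alkylation may take place on the hemiketal oxygen of the ring-closed tautomer (C4 hydroxyl added to the aryl ketone) instead of on the free C4 hydroxyl, or be slow enough for elimination of the γ-oxygen to compete. The fallback methylates before the ketone exists. Lactone 18 would be opened with Me2AlN(OMe)Me (from AlMe3 and MeNHOMe·HCl, CH2Cl2) to the hydroxy Weinreb amide F5, which is O-methylated (NaH, MeI, THF, 0 °C) to the methoxy Weinreb amide F6. Addition of 20 at −78 °C should give the methoxy aryl ketone silyl enol ether F7, and Saegusa–Ito oxidation with Pd(OAc)2 in MeCN gives target 24 directly.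

Further compounds
F1 | step 7 | 3-[(2R)-4-allyl-6-oxo-3,6-dihydro-2H-pyran-2-yl]propanoic acid | C=CCC1=CC(=O)O[C@H](CCC(=O)O)C1
F2 | step 7 | Se-phenyl 3-[(2R)-4-allyl-6-oxo-3,6-dihydro-2H-pyran-2-yl]propaneselenoate | C=CCC1=CC(=O)O[C@H](CCC(=O)[Se]c2ccccc2)C1
F3 | step 11 | (1R,4R,5S)-5-allyl-6-[(tert-butyldimethylsilyl)oxy]-4-methyl-2-oxabicyclo[3.3.1]non-6-en-3-ol (lactol, anomeric mixture) | C=CC[C@@]12[C@@H](C)C(O)O[C@@H](C1)CC=C2O[Si](C)(C)C(C)(C)C
F4 | step 11 | (2R)-2-[(1S,5R)-1-allyl-2-[(tert-butyldimethylsilyl)oxy]-5-hydroxycyclohex-2-en-1-yl]-1-(3,4-dimethoxyphenyl)propan-1-ol (carbinol epimers) | C=CC[C@@]1([C@@H](C)C(O)c2ccc(OC)c(OC)c2)C[C@H](O)CC=C1O[Si](C)(C)C(C)(C)C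
F5 | step 13 | (2R)-2-[(1S,5R)-1-allyl-2-[(tert-butyldimethylsilyl)oxy]-5-hydroxycyclohex-2-en-1-yl]-N-methoxy-N-methylpropanamide | C=CC[C@@]1([C@@H](C)C(=O)N(C)OC)C[C@H](O)CC=C1O[Si](C)(C)C(C)(C)C
F6 | step 13 | (2R)-2-[(1S,5R)-1-allyl-2-[(tert-butyldimethylsilyl)oxy]-5-methoxycyclohex-2-en-1-yl]-N-methoxy-N-methylpropanamide | C=CC[C@@]1([C@@H](C)C(=O)N(C)OC)C[C@H](OC)CC=C1O[Si](C)(C)C(C)(C)C
F7 | step 13 | (2R)-2-[(1S,5R)-1-allyl-2-[(tert-butyldimethylsilyl)oxy]-5-methoxycyclohex-2-en-1-yl]-1-(3,4-dimethoxyphenyl)propan-1-one | C=CC[C@@]1([C@@H](C)C(=O)c2ccc(OC)c(OC)c2)C[C@H](OC)CC=C1O[Si](C)(C)C(C)(C)C
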